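## Retrosynthetic overview
1. Target ⇒ per-O-benzyl tert-butyl ester (24), unmasked by TFA and then H2/Pd; O1 and the ring-C CO2H stay masked as OBn and CO2tBu until then, so the γ-hydroxy acid cannot close to a phthalide.
2. The terphenoyl unit (3,5-bridge: biaryls A–B and B–C) is closed last by Cu(II)/amine oxidative coupling of three free-phenol gallates on an open-chain 1-C-aryl-D-glucitol.
3. That open chain comes from ring-opening, chelation-controlled reduction of a 1-C-aryl-glucopyranose hemiketal (ring O5 is the latent 5-OH). The 4,6-(S)-HHDP was made earlier by intramolecular Ullmann coupling on the pyranose 4,6-diester.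
4. The C1–aryl bond comes from ArMgX + tetra-O-TMS-gluconolactone.
5. Rings are formed in this order: pyranose C-aryl glycoside, then 4,6-HHDP (11-membered), then pyranose opening, then A–B (11-membered), then B–C (10-membered, meta-bridged).

**Assumptions**
- The biaryl axes have the natural (S) configuration; the target SMILES carries no axial descriptors.
- Methyl 3,4-bis(benzyloxy)-5-hydroxybenzoate, 3,4,5-tris(benzyloxy)benzoic acid and D-glucono-1,5-lactone are commercial.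
- The target is the open hydroxy-acid exactly as drawn.
- Ar_C (ring C, attached through the carbon that will bond C1) = 4-allyloxy-5,6-bis(benzyloxy)-2-(tert-butoxycarbonyl)phenyl.
- AllGal = 5-allyloxy-3,4-bis(benzyloxy)benzoyl.

## Route

**Step 1**
Reactants: 1 methyl 3,4-bis(benzyloxy)-5-hydroxybenzoate
Product: 2 methyl 3,4-bis(benzyloxy)-5-hydroxy-2-iodobenzoate
Conditions: NIS, MeCN, 0 °C → rt
Reagents that add atoms: N-iodosuccinimide, O=C1CCC(=O)N1I
Why: Electrophilic aromatic iodination goes para to the free phenol (C2), fixing the iodine next to the OBn; no stereocenter.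

**Step 2**
Reactants: 2
Product: 3 methyl 5-allyloxy-3,4-bis(benzyloxy)-2-iodobenzoate
Conditions: allyl bromide, K2CO3, DMF, rt
Reagents that add atoms: allyl bromide, C=CCBr
Why: Williamson O-allylation masks the phenol (removed later by Pd(0)); no stereocenter.

**Step 3**
Reactants: 3
Product: 4 5-allyloxy-3,4-bis(benzyloxy)-2-iodobenzoic acid
Conditions: LiOH, THF/MeOH/H2O, 50 °C
Reagents that add atoms: water, O
Why: Ester saponification; no stereocenter.

**Step 4**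
Reactants: 4
Product: 5 tert-butyl 5-allyloxy-3,4-bis(benzyloxy)-2-iodobenzoate
Conditions: Boc2O, DMAP, t-BuOH, THF, 40 °C
Reagents that add atoms: tert-butanol, CC(C)(C)O
Why: Boc2O activation then tBuOH gives a hindered ester that resists the Grignard and borohydride steps and cannot lactonize onto a later C1-alkoxide; no stereocenter.

**Step 5**
Reactants: 1
Product: 6 methyl 5-allyloxy-3,4-bis(benzyloxy)benzoate
Conditions: allyl bromide, K2CO3, DMF, rt
Reagents that add atoms: allyl bromide, C=CCBr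
Why: O-allylation as in step 2; no stereocenter.

**Step 6**
Reactants: 6
Product: 7 5-allyloxy-3,4-bis(benzyloxy)benzoic acid
Conditions: LiOH, THF/MeOH/H2O, 50 °C
Reagents that add atoms: water, O
Why: Saponification gives the aroyl donor for rings A and B; no stereocenter.

**Step 7**
Reactants: 8 3,4,5-tris(benzyloxy)benzoic acid
Product: 9 3,4,5-tris(benzyloxy)-2-iodobenzoic acid
Conditions: NIS, cat. TFA, MeCN, rt
Reagents that add atoms: N-iodosuccinimide, O=C1CCC(=O)N1I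
Why: The ring is symmetric, so iodination gives a single isomer, the ortho-iodo donor for the Ullmann HHDP; no stereocenter.

**Step 8**
Reactants: 10 D-glucono-1,5-lactone
Product: 11 2,3,4,6-tetra-O-TMS-D-glucono-1,5-lactone
Conditions: TMSCl, N-methylmorpholine, THF, 0 °C → rt
Reagents that add atoms: chlorotrimethylsilane, C[Si](C)(C)Cl
Why: Per-silylation protects the hydroxyls so the lactone can take an organometallic; the D-gluco centers C2–C5 are untouched.

**Step 9**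
Reactants: 5, 11
Product: 12 methyl 1-C-(Ar_C)-α-D-glucopyranoside (a ketal; OMe α, aryl β)
Conditions: (i) 5, iPrMgCl·LiCl, THF, –40 °C; (ii) add 11, –40 → 0 °C; (iii) CSA (cat.), MeOH, 0 °C → rt
Reagents that add atoms: methanol, CO
Why: Halogen–magnesium exchange tolerates the tBu ester; 1,2-addition to the lactone gives the lactol, and acid/MeOH removes TMS and forms the methyl ketal (C1 is anomeric and later converges at step 16).

**Step 10**
Reactants: 12
Product: 13 4,6-O-di-tert-butylsilylene derivative of 12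
Conditions: (t-Bu)2Si(OTf)2, pyridine, DMF, –40 °C
Reagents that add atoms: di-tert-butylsilyl bis(triflate), CC(C)(C)[Si](OS(=O)(=O)C(F)(F)F)(OS(=O)(=O)C(F)(F)F)C(C)(C)C
Why: Silylene formation is selective for the 1,3-related 4,6-diol (silylene protection), leaving the 2,3-diol free; it is removed later by fluoride without acid.

**Step 11**
Reactants: 13, 7
Product: 14 3-O-AllGal derivative of 13
Conditions: EDC·HCl, DMAP, CH2Cl2, rt
Reagents that add atoms: none (7 is the acyl donor)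
Why: Steglich esterification is selective for O3 because O2 sits next to the quaternary, aryl-bearing C1; no new stereocenter.

**Step 12**
Reactants: 14
Product: 15 2-O-benzyl derivative of 14
Conditions: 2-benzyloxy-1-methylpyridinium triflate, MgO, PhCF3, 85 °C
Reagents that add atoms: 2-benzyloxy-1-methylpyridinium triflate, C[n+]1ccccc1OCc1ccccc1.[O-]S(=O)(=O)C(F)(F)F
Why: Neutral benzyl transfer (Dudley-type O-benzylation) avoids acyl migration and ketal cleavage; O2 becomes the permanent OBn.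

**Step 13**
Reactants: 15
Product: 16 4,6-diol
Conditions: HF·pyridine, THF/pyridine, 0 °C → rt
Reagents that add atoms: none
Why: Fluoride cleaves the silylene (silyl ether deprotection) and leaves the esters, allyl ethers, ketal and benzyl ethers intact.

**Step 14**
Reactants: 16, 9 (2.6 equiv)
Product: 17 4,6-bis-O-(3,4,5-tris(benzyloxy)-2-iodobenzoyl) derivative
Conditions: EDC·HCl, DMAP, CH2Cl2, rt
Reagents that add atoms: none (9 is the acyl donor)
Why: Double Steglich esterification of the only free hydroxyls; no stereocenter.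

**Step 15**
Reactants: 17
Product: 18 4,6-O-(S)-HHDP compound (hexakis-OBn)
Conditions: activated Cu powder, DMF, 140 °C
Reagents that add atoms: none
Why: Intramolecular Ullmann biaryl coupling; the 11-membered bridge across the 4,6-diol of the 4C1 pyranose forces the (S) axis, as in known 4,6-HHDP syntheses.

**Step 16**
Reactants: 18
Product: 19 lactol (hemiketal, anomeric mixture)
Conditions: TsOH·H2O (cat.), THF/H2O, 50 °C
Reagents that add atoms: water, O
Why: Acid-catalysed ketal hydrolysis, a tertiary benzylic ketal being labile; the C1 configuration is lost, as intended.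

**Step 17**
Reactants: 19
Product: 20 open-chain (1S)-1-C-(Ar_C)-2-O-benzyl-3-O-AllGal-4,6-O-HHDP-D-glucitol (free O1-H and O5-H)
Conditions: Zn(BH4)2, THF, –20 → 0 °C
Reagents that add atoms: none (hydride supplies only H)
Why: The ring-open keto form is reduced by chelation-controlled hydride delivery (Cram-chelate model). Zn binds the C1 carbonyl O and the 2-OBn, and hydride enters the face opposite the C3 substituent, giving the target C1 configuration (O1 on the right in the Fischer projection, i.e. as in the target). O5 is now free as the latent 5-OH.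

**Step 18**
Reactants: 20, 7
Product: 21 5-O-AllGal derivative of 20
Conditions: EDC·HCl, DMAP, CH2Cl2, rt
Reagents that add atoms: none (7 is the acyl donor)
Why: O5 is more accessible than the hindered benzylic O1, so Steglich acylation is chemoselective; no stereocenter.

**Step 19**
Reactants: 21
Product: 22 tris-phenol (the three allyl ethers cleaved)
Conditions: Pd(PPh3)4 (cat.), PhSiH3, CH2Cl2, rt
Reagents that add atoms: none
Why: Pd(0)-catalysed deallylation (π-allyl transfer to silane) unmasks the 5-OH of rings A, B and C, leaving Bn, tBu ester and all aryl esters.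

**Step 20**
Reactants: 22
Product: 23 NHTP compound (biaryls A–B and B–C formed; free phenols A5, B5, Cd)
Conditions: CuCl2, n-BuNH2, O2, CH2Cl2/MeOH, 0 °C → rt
Reagents that add atoms: none
Why: Cu(II)–amine phenol oxidative coupling (phenoxyl radical at the positions para/ortho to the free OH) closes the 3,5-bridged A–B biaryl, then the B–C biaryl, in two oxidative C–C couplings that lose 4 H. The macrocyclic tether from O3, O5 and C1 sets both new axes (S).

**Step 21**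
Reactants: 23
Product: 24 tetra-O-benzyl derivative (three phenols + O1)
Conditions: 2-benzyloxy-1-methylpyridinium triflate (excess), MgO, PhCF3, 85 °C
Reagents that add atoms: 2-benzyloxy-1-methylpyridinium triflate, C[n+]1ccccc1OCc1ccccc1.[O-]S(=O)(=O)C(F)(F)F
Why: Neutral O-benzylation caps the phenols (so they cannot oxidize or migrate) and O1 (so the γ-hydroxy acid cannot lactonize later).

**Step 22**
Reactants: 24
Product: 25 free acid (tBu ester cleaved)
Conditions: TFA, CH2Cl2, anisole, 0 °C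
Reagents that add atoms: none
Why: SN1-type tert-butyl ester cleavage; the benzyl ethers, aryl lactones and O1–Bn survive, and O1 is still protected against phthalide formation.

**Step 23**
Reactants: 25
Product: 26 target
Conditions: H2 (1 atm), Pd(OH)2/C, THF/MeOH, rt
Reagents that add atoms: none
Why: Hydrogenolysis removes all 17 benzyl groups (15 aryl OBn, O1, O2) under neutral conditions, and the stereocenters are untouched.

## Compound list
(SMILES shown with the aryl/aroyl groups written out in full.)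

1 | methyl 3,4-bis(benzyloxy)-5-hydroxybenzoate | COC(=O)c1cc(O)c(OCc2ccccc2)c(OCc2ccccc2)c1 | starting material
2 | methyl 3,4-bis(benzyloxy)-5-hydroxy-2-iodobenzoate | COC(=O)c1cc(O)c(OCc2ccccc2)c(OCc2ccccc2)c1I | intermediate
3 | methyl 5-allyloxy-3,4-bis(benzyloxy)-2-iodobenzoate | COC(=O)c1cc(OCC=C)c(OCc2ccccc2)c(OCc2ccccc2)c1I | intermediate
4 | 5-allyloxy-3,4-bis(benzyloxy)-2-iodobenzoic acid | OC(=O)c1cc(OCC=C)c(OCc2ccccc2)c(OCc2ccccc2)c1I | intermediate
5 | tert-butyl 5-allyloxy-3,4-bis(benzyloxy)-2-iodobenzoate | CC(C)(C)OC(=O)c1cc(OCC=C)c(OCc2ccccc2)c(OCc2ccccc2)c1I | intermediate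
6 | methyl 5-allyloxy-3,4-bis(benzyloxy)benzoate | COC(=O)c1cc(OCC=C)c(OCc2ccccc2)c(OCc2ccccc2)c1 | intermediate
7 | 5-allyloxy-3,4-bis(benzyloxy)benzoic acid | OC(=O)c1cc(OCC=C)c(OCc2ccccc2)c(OCc2ccccc2)c1 | intermediate
8 | 3,4,5-tris(benzyloxy)benzoic acid | OC(=O)c1cc(OCc2ccccc2)c(OCc2ccccc2)c(OCc2ccccc2)c1 | starting material
9 | 3,4,5-tris(benzyloxy)-2-iodobenzoic acid | OC(=O)c1cc(OCc2ccccc2)c(OCc2ccccc2)c(OCc2ccccc2)c1I | intermediate
10 | D-glucono-1,5-lactone | C([C@@H]1[C@H]([C@@H]([C@H](C(=O)O1)O)O)O)O | starting material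
11 | 2,3,4,6-tetra-O-TMS-D-glucono-1,5-lactone | C([C@@H]1[C@H]([C@@H]([C@H](C(=O)O1)O[Si](C)(C)C)O[Si](C)(C)C)O[Si](C)(C)C)O[Si](C)(C)C | intermediate
12 | methyl 1-C-(Ar_C)-α-D-glucopyranoside | C([C@@H]1[C@H]([C@@H]([C@H]([C@](OC)(c2c(C(=O)OC(C)(C)C)cc(OCC=C)c(OCc3ccccc3)c2OCc2ccccc2)O1)O)O)O)O | intermediate
13 | 4,6-O-(di-tert-butylsilylene) derivative of 12 | C([C@@H]1[C@H]([C@@H]([C@H]([C@](OC)(c2c(C(=O)OC(C)(C)C)cc(OCC=C)c(OCc3ccccc3)c2OCc2ccccc2)O1)O)O)O%10)O[Si]%10(C(C)(C)C)C(C)(C)C | intermediate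
14 | 3-O-AllGal derivative of 13 | C([C@@H]1[C@H]([C@@H]([C@H]([C@](OC)(c2c(C(=O)OC(C)(C)C)cc(OCC=C)c(OCc3ccccc3)c2OCc2ccccc2)O1)O)OC(=O)c4cc(OCC=C)c(OCc5ccccc5)c(OCc5ccccc5)c4)O%10)O[Si]%10(C(C)(C)C)C(C)(C)C | intermediate
15 | 2-O-benzyl derivative of 14 | C([C@@H]1[C@H]([C@@H]([C@H]([C@](OC)(c2c(C(=O)OC(C)(C)C)cc(OCC=C)c(OCc3ccccc3)c2OCc2ccccc2)O1)OCc6ccccc6)OC(=O)c4cc(OCC=C)c(OCc5ccccc5)c(OCc5ccccc5)c4)O%10)O[Si]%10(C(C)(C)C)C(C)(C)C | intermediate
16 | 4,6-diol (2-OBn, 3-OAllGal) | C([C@@H]1[C@H]([C@@H]([C@H]([C@](OC)(c2c(C(=O)OC(C)(C)C)cc(OCC=C)c(OCc3ccccc3)c2OCc2ccccc2)O1)OCc6ccccc6)OC(=O)c4cc(OCC=C)c(OCc5ccccc5)c(OCc5ccccc5)c4)O)O | intermediate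
17 | 4,6-bis(2-iodo-3,4,5-tribenzyloxybenzoate) of 16 | C([C@@H]1[C@H]([C@@H]([C@H]([C@](OC)(c2c(C(=O)OC(C)(C)C)cc(OCC=C)c(OCc3ccccc3)c2OCc2ccccc2)O1)OCc6ccccc6)OC(=O)c4cc(OCC=C)c(OCc5ccccc5)c(OCc5ccccc5)c4)OC(=O)c7cc(OCc8ccccc8)c(OCc8ccccc8)c(OCc8ccccc8)c7I)OC(=O)c7cc(OCc8ccccc8)c(OCc8ccccc8)c(OCc8ccccc8)c7I | intermediate
18 | 4,6-O-(S)-HHDP pyranosyl ketal | C%13[C@@H]1[C@H]([C@@H]([C@H]([C@](OC)(c2c(C(=O)OC(C)(C)C)cc(OCC=C)c(OCc3ccccc3)c2OCc2ccccc2)O1)OCc6ccccc6)OC(=O)c4cc(OCC=C)c(OCc5ccccc5)c(OCc5ccccc5)c4)OC(=O)c7cc(OCc8ccccc8)c(OCc8ccccc8)c(OCc8ccccc8)c7-c7c(OCc8ccccc8)c(OCc8ccccc8)c(OCc8ccccc8)cc7C(=O)O%13 | intermediate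
19 | lactol (hemiketal) from 18 (C1 undefined) | C%13[C@@H]1[C@H]([C@@H]([C@H](C(O)(c2c(C(=O)OC(C)(C)C)cc(OCC=C)c(OCc3ccccc3)c2OCc2ccccc2)O1)OCc6ccccc6)OC(=O)c4cc(OCC=C)c(OCc5ccccc5)c(OCc5ccccc5)c4)OC(=O)c7cc(OCc8ccccc8)c(OCc8ccccc8)c(OCc8ccccc8)c7-c7c(OCc8ccccc8)c(OCc8ccccc8)c(OCc8ccccc8)cc7C(=O)O%13 | intermediate
20 | open-chain 1-aryl-D-glucitol with free O1-H and O5-H | [C@H](O)(c2c(C(=O)OC(C)(C)C)cc(OCC=C)c(OCc3ccccc3)c2OCc2ccccc2)[C@H](OCc6ccccc6)[C@@H](OC(=O)c4cc(OCC=C)c(OCc5ccccc5)c(OCc5ccccc5)c4)[C@H](OC(=O)c7cc(OCc8ccccc8)c(OCc8ccccc8)c(OCc8ccccc8)c7-c7c(OCc8ccccc8)c(OCc8ccccc8)c(OCc8ccccc8)cc7C(=O)O%13)[C@H](O)C%13 | intermediate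
21 | 5-O-AllGal derivative of 20 | [C@H](O)(c2c(C(=O)OC(C)(C)C)cc(OCC=C)c(OCc3ccccc3)c2OCc2ccccc2)[C@H](OCc6ccccc6)[C@@H](OC(=O)c4cc(OCC=C)c(OCc5ccccc5)c(OCc5ccccc5)c4)[C@H](OC(=O)c7cc(OCc8ccccc8)c(OCc8ccccc8)c(OCc8ccccc8)c7-c7c(OCc8ccccc8)c(OCc8ccccc8)c(OCc8ccccc8)cc7C(=O)O%13)[C@H](OC(=O)c4cc(OCC=C)c(OCc5ccccc5)c(OCc5ccccc5)c4)C%13 | intermediate
22 | tris-phenol (deallylated 21) | [C@H](O)(c2c(C(=O)OC(C)(C)C)cc(O)c(OCc3ccccc3)c2OCc2ccccc2)[C@H](OCc6ccccc6)[C@@H](OC(=O)c4cc(O)c(OCc5ccccc5)c(OCc5ccccc5)c4)[C@H](OC(=O)c7cc(OCc8ccccc8)c(OCc8ccccc8)c(OCc8ccccc8)c7-c7c(OCc8ccccc8)c(OCc8ccccc8)c(OCc8ccccc8)cc7C(=O)O%13)[C@H](OC(=O)c4cc(O)c(OCc5ccccc5)c(OCc5ccccc5)c4)C%13 | intermediate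
23 | NHTP/HHDP compound with three free phenols | [C@H](O)(c2c(C(=O)OC(C)(C)C)c%11c(O)c(OCc3ccccc3)c2OCc2ccccc2)[C@H](OCc6ccccc6)[C@@H](OC(=O)c4c%11c(O)c(OCc5ccccc5)c(OCc5ccccc5)c4%12)[C@H](OC(=O)c7cc(OCc8ccccc8)c(OCc8ccccc8)c(OCc8ccccc8)c7-c7c(OCc8ccccc8)c(OCc8ccccc8)c(OCc8ccccc8)cc7C(=O)O%13)[C@H](OC(=O)c9c%12c(OCc8ccccc8)c(OCc8ccccc8)c(O)c9)C%13 | intermediate
24 | tetra-O-benzylated 23 (per-O-benzyl tBu ester) | [C@H](OCc8ccccc8)(c2c(C(=O)OC(C)(C)C)c%11c(OCc3ccccc3)c(OCc3ccccc3)c2OCc2ccccc2)[C@H](OCc6ccccc6)[C@@H](OC(=O)c4c%11c(OCc5ccccc5)c(OCc5ccccc5)c(OCc5ccccc5)c4%12)[C@H](OC(=O)c7cc(OCc8ccccc8)c(OCc8ccccc8)c(OCc8ccccc8)c7-c7c(OCc8ccccc8)c(OCc8ccccc8)c(OCc8ccccc8)cc7C(=O)O%13)[C@H](OC(=O)c9c%12c(OCc8ccccc8)c(OCc8ccccc8)c(OCc8ccccc8)c9)C%13 | intermediate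
25 | free-acid per-O-benzyl compound | [C@H](OCc8ccccc8)(c2c(C(=O)O)c%11c(OCc3ccccc3)c(OCc3ccccc3)c2OCc2ccccc2)[C@H](OCc6ccccc6)[C@@H](OC(=O)c4c%11c(OCc5ccccc5)c(OCc5ccccc5)c(OCc5ccccc5)c4%12)[C@H](OC(=O)c7cc(OCc8ccccc8)c(OCc8ccccc8)c(OCc8ccccc8)c7-c7c(OCc8ccccc8)c(OCc8ccccc8)c(OCc8ccccc8)cc7C(=O)O%13)[C@H](OC(=O)c9c%12c(OCc8ccccc8)c(OCc8ccccc8)c(OCc8ccccc8)c9)C%13 | intermediate
26 | target | O=C1OC[C@H]2OC(=O)c3cc(O)c(O)c(O)c3-c3c(O)c(O)c(O)c4c3C(=O)O[C@H]([C@@H](O)[C@@H](O)c3c(O)c(O)c(O)c-4c3C(=O)O)[C@@H]2OC(=O)c2cc(O)c(O)c(O)c2-c2c1cc(O)c(O)c2O | target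

## Totals
- Total steps: 23.
- Longest linear sequence: 19 (1 → 2 → 3 → 4 → 5 → 12 → 13 → … → 26, via the ring-C iodide).

**Three steps most likely to fail**
1. **Step 20, double oxidative coupling to the strained NHTP.** The B–C biaryl bridges meta positions on ring C. Fallback: iodinate rings A and C (NIS) and do Ir-catalysed C–H borylation of ring B, then close both biaryls by intramolecular double Suzuki–Miyaura coupling instead of phenol oxidation.
2. **Step 17, stereocontrol and acyl migration in the ring-opening reduction.** The C1 epimer may form, or an HHDP ester may migrate to the newly freed O5. Fallback: open the ring and set C1 at step-13-type stage, where the 4,6-positions are still silylene-protected and no esters can migrate, with Mitsunobu inversion (p-NO2C6H4CO2H, DIAD, PPh3) if the C1 epimer forms. Then build the 4,6-HHDP on the open-chain 4,6-diol.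
3. **Step 12, benzylation of the very hindered O2 (and the O3-over-O2 selectivity of step 11).** Fallback: swap the order, making the 2,3-stannylene (Bu2SnO) and benzylating O2 first (BnBr, Bu4NI), then aroylating O3.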